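**Retrosynthetic overview**

1. Target 12 ← tigloylation of 9α-ketol 10 ← reductive α-hydroxylation (H to C10, O to C9) of the petasol-type dienone 8 ← kinetic deconjugation of the isopetasol-type dienone 6.
2. 6 ← acid-triggered backbone rearrangement of the eudesmane allylic ester 5 (C5→C4 hydride shift, C10→C5 methyl shift, loss of H9), the eudesmane-to-eremophilane sequence of the biosynthesis.
3. 5 ← C3 allylic hydroxylation and senecioylation of eudesmadienone 2.
4. 2 ← enantioselective, protonation-initiated transannular cyclization of germacrone 1 (the germacrane-to-eudesmane ring closure of the biosynthesis).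
5. Ring order: the ten-membered ring is bought in 1; one transannular C5–C10 bond closes rings A and B together; the eremophilane skeleton then arises by rearrangement, with no further ring formation.

Assumption: eudesmane/eremophilane numbering (C1–C15) is used in all names; germacrone (the crystalline main constituent of commercial zdravets oil) is taken as a cheap commercial starting material; the chiral acid is used as the enantiomer that delivers the required sense of induction.

**Step 1**
Reactants: 1 germacrone, (3E,7E)-3,7-dimethyl-10-(propan-2-ylidene)cyclodeca-3,7-dien-1-one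
Product: 2 (5S,10R)-eudesma-4(15),7(11)-dien-8-one (trans-fused; 5α-H; 10β-CH3)
Conditions: IDPi (BINOL-derived N-triflyl imidodiphosphorimidate Brønsted acid, 5 mol %, antipode chosen to give the 5S,10R product), (CF3)3COH/CHCl3 1:1, −40 °C
Reagents that add atoms: none
Why: Proposed new method: the confined chiral acid protonates C1 of the 1(10) alkene in one of the two rapidly interconverting planar-chiral crossed conformers of 1 (dynamic kinetic selection inside the chiral ion pair), the C10 cation is captured transannularly by C5 of the 4(5) alkene through the chair–chair arrangement of the E,E-cyclodecadiene, which fixes the trans ring fusion (5α-H, 10β-CH3) and, through the catalyst, the absolute configuration at C5 and C10, and the C4 cation then loses the most accessible C15 proton to the counter-anion to give the exocyclic alkene (the conjugated 7(11) alkene is deactivated toward protonation, and minor 3-ene or 4-ene isomers are removed by chromatography); the closest known reaction types are the acid-induced transannular cyclization of germacrone to racemic eudesmadienones and IDPi-catalysed enantioselective protonation-initiated cation–olefin cyclizations.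

**Step 2**
Reactants: 2 (5S,10R)-eudesma-4(15),7(11)-dien-8-one
Product: 3 (3R,5R,10R)-3-hydroxyeudesma-4(15),7(11)-dien-8-one (3α-OH, axial)
Conditions: SeO2 (0.5 equiv), t-BuOOH (3 equiv), CH2Cl2, 0 °C to rt
Reagents that add atoms: selenium dioxide O=[Se]=O (catalytic oxygen carrier); tert-butyl hydroperoxide CC(C)(C)OO (terminal oxygen source)
Why: Sharpless–Umbreit allylic hydroxylation, in which the ene reaction of SeO2 at the electron-rich 1,1-disubstituted alkene removes the axial 3α-H (ring CH2 preferred over the ring-fusion CH) and the [2,3]-sigmatropic shift returns the exocyclic alkene while delivering oxygen axially, so the new C3 centre is 3α as is usual for methylenecyclohexanes in trans-decalins; the electron-poor enone alkene and the ketone α-CH2 do not react under these catalytic conditions.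

**Step 3**
Reactants: 3 (3R,5R,10R)-3-hydroxyeudesma-4(15),7(11)-dien-8-one; 4 3-methylbut-2-enoyl chloride (senecioyl chloride)
Product: 5 (3R,5R,10R)-3-(3-methylbut-2-enoyloxy)eudesma-4(15),7(11)-dien-8-one
Conditions: pyridine, DMAP (10 mol %), CH2Cl2, 0 °C to rt
Reagents that add atoms: 3-methylbut-2-enoyl chloride CC(C)=CC(=O)Cl
Why: DMAP-catalysed O-acylation through the acylpyridinium ion, with retention at C3; pyridine instead of a trialkylamine avoids vinylketene formation and deconjugation of the senecioyl unit.

**Step 4**
Reactants: 5 (3R,5R,10R)-3-(3-methylbut-2-enoyloxy)eudesma-4(15),7(11)-dien-8-one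
Product: 6 (3R,4R,5R)-3-(3-methylbut-2-enoyloxy)eremophila-7(11),9-dien-8-one (isopetasol 3-senecioate; 3α-O, 4β-CH3, 5β-CH3)
Conditions: Tf2NH (10 mol %), (CF3)2CHOH, 0 °C
Reagents that add atoms: none
Why: Proposed new method: protonation of the exocyclic C4=C15 alkene by the strong non-nucleophilic acid in an ionizing, non-basic solvent gives the C4 cation, which the neighbouring electron-withdrawing 3α-acyloxy group destabilizes, so the axial 5α-H migrates suprafacially to the α-face of C4 (setting 4α-H, 4β-CH3), the axial 10β-CH3 then migrates to the β-face of C5 (setting the quaternary 5β-methyl cis to the 4-methyl), and the C10 cation is discharged irreversibly by loss of H9 to the cross-conjugated dienone with regeneration of the acid, so that the configuration of C5/C10 in 5 is relayed stereospecifically to C4/C5 of 6; this is the hydride/methyl-shift sequence of eremophilane biosynthesis, and the closest known reaction types are the Westphalen–Lettré rearrangement of 5α-hydroxy steroids carrying a neighbouring acyloxy group and the acid-induced rearrangement of epoxy-eudesmanes to eremophil-9-enes.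

**Step 5**
Reactants: 6 (3R,4R,5R)-3-(3-methylbut-2-enoyloxy)eremophila-7(11),9-dien-8-one
Product: 8 (3R,4R,5R,7S)-3-(3-methylbut-2-enoyloxy)eremophila-9,11-dien-8-one (petasol 3-senecioate; 7α-isopropenyl), via lithium trienolate 7 (not isolated)
Conditions: LiN(iPr)2 (1.05 equiv), THF, −78 °C; then AcOH, −78 °C
Reagents that add atoms: none
Why: Kinetic deconjugation of an α,β-unsaturated ketone through its extended enolate, in which carbonyl-coordinated LiN(iPr)2 removes a proton from the isopropylidene methyl syn to the carbonyl oxygen (the C1 methylene lies on the far side of the ring enone, and the ketone γ-H is several pKa units more acidic than the senecioate γ-H), and low-temperature protonation of the trienolate occurs at the α-carbon C7 from the β-face (stereoelectronically preferred pseudo-axial attack), placing the isopropenyl group in the pseudo-equatorial 7α position, which is also the more stable C7 epimer.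

**Step 6**
Reactants: 8 (3R,4R,5R,7S)-3-(3-methylbut-2-enoyloxy)eremophila-9,11-dien-8-one
Product: 10 (3R,4R,5R,7S,9S,10R)-9-hydroxy-3-(3-methylbut-2-enoyloxy)eremophil-11-en-8-one, via 9α-hydroperoxide 9 (not isolated)
Conditions: Mn(dpm)3 (5 mol %), PhSiH3 (2 equiv), O2 (1 atm), iPrOH/CH2Cl2, 0 °C; then P(OEt)3
Reagents that add atoms: dioxygen O=O
Why: Mukaiyama-type hydrogen-atom-transfer reductive α-hydroxylation of an enone, in which the manganese hydride formed from Mn(dpm)3 and PhSiH3 transfers H to the β-carbon C10 on the α-face, anti to the axial 5β-methyl (trans ring fusion, 10α-H), the C9 α-keto radical is trapped by O2 on its equatorial α-face (β-attack is syn-axial to the 5-methyl) and the phosphite reduces the hydroperoxide to the 9α-ol; the conjugated enone reacts much faster than the isolated isopropenyl group or the β,β-disubstituted enoate, and no base is present that could move the 11(12) alkene into conjugation.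

**Step 7**
Reactants: 10 (3R,4R,5R,7S,9S,10R)-9-hydroxy-3-(3-methylbut-2-enoyloxy)eremophil-11-en-8-one; 11 (E)-2-methylbut-2-enoyl chloride (tigloyl chloride)
Product: 12 (3R,4R,5R,7S,9S,10R)-3-(3-methylbut-2-enoyloxy)-9-[(E)-2-methylbut-2-enoyloxy]eremophil-11-en-8-one (CNP0164025.1)
Conditions: pyridine, DMAP (10 mol %), CH2Cl2, 0 °C
Reagents that add atoms: (E)-2-methylbut-2-enoyl chloride C/C=C(\C)C(=O)Cl
Why: DMAP-catalysed acylation of the equatorial ketol hydroxyl with retention at C9; the tigloyl group is the stable E isomer, and the weak base at 0 °C leaves the β,γ-alkene and the enolizable C7 and C9 centres (both already in their equatorial configurations) unchanged.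

**Compound list**

1 | germacrone, (3E,7E)-3,7-dimethyl-10-(propan-2-ylidene)cyclodeca-3,7-dien-1-one | C/C1=C\CC/C(C)=C/CC(=C(C)C)C(=O)C1 | starting material
2 | (5S,10R)-eudesma-4(15),7(11)-dien-8-one | C=C1CCC[C@]2(C)CC(=O)C(=C(C)C)C[C@@H]12 | intermediate
3 | (3R,5R,10R)-3-hydroxyeudesma-4(15),7(11)-dien-8-one | C=C1[C@H](O)CC[C@]2(C)CC(=O)C(=C(C)C)C[C@@H]12 | intermediate
4 | 3-methylbut-2-enoyl chloride (senecioyl chloride) | CC(C)=CC(=O)Cl | starting material
5 | (3R,5R,10R)-3-(3-methylbut-2-enoyloxy)eudesma-4(15),7(11)-dien-8-one | C=C1[C@H](OC(=O)C=C(C)C)CC[C@]2(C)CC(=O)C(=C(C)C)C[C@@H]12 | intermediate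
6 | (3R,4R,5R)-3-(3-methylbut-2-enoyloxy)eremophila-7(11),9-dien-8-one | CC(C)=C1C[C@]2(C)[C@@H](C)[C@H](OC(=O)C=C(C)C)CCC2=CC1=O | intermediate
7 | lithium (3R,4R,5R)-3-(3-methylbut-2-enoyloxy)eremophila-7,9,11-trien-8-olate | [Li+].C=C(C)C=1C[C@]2(C)[C@@H](C)[C@H](OC(=O)C=C(C)C)CCC2=CC=1[O-] | intermediate (not isolated)
8 | (3R,4R,5R,7S)-3-(3-methylbut-2-enoyloxy)eremophila-9,11-dien-8-one | C=C(C)[C@@H]1C[C@]2(C)[C@@H](C)[C@H](OC(=O)C=C(C)C)CCC2=CC1=O | intermediate
9 | (3R,4R,5R,7S,9S,10R)-9-hydroperoxy-3-(3-methylbut-2-enoyloxy)eremophil-11-en-8-one | C=C(C)[C@@H]1C[C@]2(C)[C@@H](C)[C@H](OC(=O)C=C(C)C)CC[C@H]2[C@H](OO)C1=O | intermediate (not isolated)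
10 | (3R,4R,5R,7S,9S,10R)-9-hydroxy-3-(3-methylbut-2-enoyloxy)eremophil-11-en-8-one | C=C(C)[C@@H]1C[C@]2(C)[C@@H](C)[C@H](OC(=O)C=C(C)C)CC[C@H]2[C@H](O)C1=O | intermediate
11 | (E)-2-methylbut-2-enoyl chloride (tigloyl chloride) | C/C=C(\C)C(=O)Cl | starting material
12 | (3R,4R,5R,7S,9S,10R)-3-(3-methylbut-2-enoyloxy)-9-[(E)-2-methylbut-2-enoyloxy]eremophil-11-en-8-one | C=C(C)[C@@H]1C[C@]2(C)[C@@H](C)[C@H](OC(=O)C=C(C)C)CC[C@H]2[C@H](OC(=O)/C(C)=C/C)C1=O | target

**Totals**

Total steps: 7. Longest linear sequence: 7 (from 1).

**Steps most likely to fail, with fallbacks**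

Step 1 (enantioselectivity and regiochemistry of proton loss in the catalytic transannular cyclization). The fallback takes the absolute configuration from a kinetic resolution instead of an asymmetric protonation; it sets out from 1 and comes back at 5. Germacrone 1 is cyclized with an achiral acid (TsOH, CH2Cl2, 0 °C, the known racemic reaction) to racemic eudesma-4(15),7(11)-dien-8-one F1. SeO2/t-BuOOH as in step 2 gives racemic 3α-hydroxyeudesma-4(15),7(11)-dien-8-one F2. Acylative kinetic resolution of this secondary allylic alcohol with 3-methylbut-2-enoic anhydride, the isothiourea acyl-transfer catalyst (R)-benzotetramisole and iPr2NEt in CHCl3 at 0 °C, stopped near 45% conversion, then esterifies the (3R)-enantiomer selectively to 5. The unreacted (3S,5S,10S)-3-hydroxyeudesma-4(15),7(11)-dien-8-one F3 is separated by chromatography.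

Step 4 (the acyloxy group may capture the C4 cation, or the allylic ester may ionize in strong acid, instead of the hydride/methyl shifts). The fallback generates the same C4 cation without protic acid, by metal-hydride hydrogen-atom transfer and radical–polar crossover; it sets out from 5 and comes back at 6. Compound 5 is treated with the cobalt salen complex N,N'-bis(3,5-di-tert-butylsalicylidene)cyclohexane-1,2-diaminocobalt (divalent cobalt, 5 mol %), N-fluoro-2,4,6-trimethylpyridinium tetrafluoroborate and PhSiH3 in (CF3)2CHOH/PhCF3 at 0 °C. H-atom transfer to C15 gives the tertiary C4 radical, which is oxidized at cobalt to the cation, and this undergoes the same 5α-H shift, 10β-methyl shift and loss of H9 to give 6. This fallback forms no compound outside the list (none F0).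

Step 5 (competing deprotonation at C1 or at the senecioate, and the configuration at C7). The fallback replaces hard enolization by soft enolization to an isolable silyl trienol ether, followed by α-selective protodesilylation; it sets out from 6 and comes back at 8. Compound 6 with TBSOTf and Et3N in CH2Cl2 (−78 to 0 °C) gives, under reversible conditions and without strong base, (3R,4R,5R)-8-(tert-butyldimethylsilyloxy)-3-(3-methylbut-2-enoyloxy)eremophila-7,9,11-triene F4. This isomer is favoured over the 1(10),7(11),8-triene because it avoids allylic strain between the isopropylidene methyl and the silyloxy group, and it can be purified from that regioisomer. Treatment with Bu4NF/AcOH in THF at −78 °C releases the dienolate in the presence of the proton source, which protonates it at C7 to give 8.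

**Further compounds**

F1 | step 1 | racemic eudesma-4(15),7(11)-dien-8-one (1:1 mixture of 2 and its enantiomer) | C=C1CCC[C@]2(C)CC(=O)C(=C(C)C)C[C@@H]12.C=C1CCC[C@@]2(C)CC(=O)C(=C(C)C)C[C@H]12
F2 | step 1 | racemic 3α-hydroxyeudesma-4(15),7(11)-dien-8-one (1:1 mixture of 3 and its enantiomer) | C=C1[C@H](O)CC[C@]2(C)CC(=O)C(=C(C)C)C[C@@H]12.C=C1[C@@H](O)CC[C@@]2(C)CC(=O)C(=C(C)C)C[C@H]12
F3 | step 1 | (3S,5S,10S)-3-hydroxyeudesma-4(15),7(11)-dien-8-one (unreacted enantiomer) | C=C1[C@@H](O)CC[C@@]2(C)CC(=O)C(=C(C)C)C[C@H]12
F0 | step 4 | none | none
F4 | step 5 | (3R,4R,5R)-8-(tert-butyldimethylsilyloxy)-3-(3-methylbut-2-enoyloxy)eremophila-7,9,11-triene | C=C(C)C=1C[C@]2(C)[C@@H](C)[C@H](OC(=O)C=C(C)C)CCC2=CC=1O[Si](C)(C)C(C)(C)C
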